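**Retrosynthetic overview** (chromene numbering: O1, C2(CH3)2, C3=C4, C4a stereocentre, C5=O, C6 isobutyryl, C7 OH, C8 prenyl, C8a)
1. C3=C4 is cut by ring-closing olefin metathesis of diene 10, run last on the unprotected triketone. It joins two alkene CH carbons of like polarity, and both propenyl geometries of 10 converge on the one ring alkene.
2. Enabling feature: O1 sits on sp2 C8a, the ring neighbour of quaternary C4a, so the enol ether O1–C8a=C8 of the carbocycle holds the O1–C2(CH3)2–CH=CH2 arm and the C4a alkenyl arm 1,2 and syn. C2 and C4a are both fully substituted, so no olefin migration is possible, and the ring closed is a six-membered 2H-pyran.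
3. The C4a stereocentre comes from a palladium-catalysed asymmetric allylic dearomatisation that desymmetrises the symmetric aryl ether 6. O1 lies on its symmetry axis between the two homotopic prenyl-bearing carbons (later C4a and C8), so the position of the ether oxygen is fixed by symmetry. The allyl group is then moved to propenyl.
4. Ether 6 comes from commercial phlorisobutyrophenone 1 by double C-prenylation and para-selective O-(1,1-dimethylpropargyl)ation. The alkyne is semihydrogenated only after the palladium step.
5. Ring order: the carbocycle is the aromatic ring of 1, dearomatised in step 3; the pyran ring is closed last, in step 6.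

Key step: step 6

Assumption: phlorisobutyrophenone (1) is taken as a commercial acylphloroglucinol; all β-triketones are drawn in the enol tautomer of the target SMILES, and the CIP descriptors refer to these drawings.

**Step 1**
Reactants: 1 phlorisobutyrophenone; 2 prenyl bromide
Product: 4 deoxycohumulone, via monoprenyl ketone 3 (not isolated)
Conditions: 2 (2.1 equiv), 10% aq. KOH, 0 °C
Reagents that add atoms: prenyl bromide (2), CC(C)=CCBr
Why: Double C-alkylation of the ambident acylphloroglucinol phenoxide in water (Friedel–Crafts-type C-prenylation of a phenoxide, the classical route to deoxyhumulones), in which hydrogen bonding to the oxygens steers the soft allylic bromide to the two free ring carbons; no stereocentre is formed.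

**Step 2**
Reactants: 4 deoxycohumulone; 5 3-chloro-3-methylbut-1-yne
Product: 6 aryl 1,1-dimethylpropargyl ether (symmetric)
Conditions: 5 (1.5 equiv), CuCl2·2H2O (2 mol %), DBU (1.5 equiv), MeCN, 0 °C
Reagents that add atoms: 3-chloro-3-methylbut-1-yne (5), CC(C)(Cl)C#C
Why: Copper-catalysed propargylic etherification (copper acetylide/allenylidene substitution at the tertiary carbon) of the one non-chelated and most acidic hydroxyl, the 4-OH para to the ketone, which lies on the symmetry axis of 4 so that the product stays symmetric; no stereocentre is formed.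

**Step 3**
Reactants: 6 aryl 1,1-dimethylpropargyl ether; 7 allyl methyl carbonate
Product: 8 (6S)-6-allyl dienone propargyl ether
Conditions: 7 (1.05 equiv), [Pd(C3H5)Cl]2 (2.5 mol %), trans-N,N′-bis[2-(diphenylphosphino)benzoyl]cyclohexane-1,2-diamine (7.5 mol %; whichever enantiomer leads to the (6S) product in a test run), 1,4-dioxane, 0 °C to rt
Reagents that add atoms: allyl methyl carbonate (7), C=CCOC(=O)OC
Why: Asymmetric Tsuji–Trost allylation with dearomatisation (asymmetric allylic dearomatisation of a phenol): the chelated phenoxide of symmetric 6 attacks the cationic π-allylpalladium complex through one of the two enantiotopic faces of a prenyl-bearing carbon inside the chiral pocket of the bisphosphine, which sets C6 (the later C4a) as S, while the ether on O5 prevents a second C-allylation and the mild temperature prevents the [3,3] allyl shift to C4 that would interconvert the enantiomers.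

**Step 4**
Reactants: 8 (6S)-6-allyl dienone propargyl ether
Product: 9 (6S)-6-allyl dienone 1,1-dimethylallyl ether
Conditions: H2 (1 atm), Pd/CaCO3 poisoned with Pb(OAc)2 (Lindlar catalyst), quinoline, EtOAc, rt, stopped after 1 equiv H2
Reagents that add atoms: none
Why: Lindlar semihydrogenation: the terminal alkyne is adsorbed on the lead-poisoned palladium surface far more strongly than the mono- and trisubstituted alkenes, so uptake of one equivalent of H2 at room temperature should stop at the vinyl ether arm without touching the stereocentre.

**Step 5**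
Reactants: 9 (6S)-6-allyl dienone 1,1-dimethylallyl ether
Product: 10 (6R)-6-[(E)-propenyl] diene
Conditions: [(C5H5)Ru(NCMe)(L)]PF6 (3 mol %; L = 2-(diisopropylphosphino)-4-tert-butyl-1-methylimidazole, κ2-P,N), acetone, rt
Reagents that add atoms: none
Why: Bifunctional ruthenium-catalysed positional alkene isomerisation (allyl to (E)-prop-1-enyl): only the C-allyl group combines a monosubstituted alkene with an allylic C–H, the tertiary allyl ether has no allylic hydrogen and the prenyl alkenes are trisubstituted, the quaternary centre stops migration after one position, and the stereocentre is untouched (the descriptor changes from S to R only because propenyl outranks prenyl in the CIP order) and is now immune to [3,3] racemisation.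

**Step 6**
Reactants: 10 (6R)-6-[(E)-propenyl] diene
Product: 11 CNP0119032.1 (target)
Conditions: second-generation Hoveyda–Grubbs catalyst RuCl2(SIMes)(=CH-C6H4-2-O-i-Pr) (5–10 mol %), CH2Cl2 (5 mM), 40 °C, argon purge
Reagents that add atoms: none
Why: Ring-closing olefin metathesis: the ruthenium alkylidene loads onto the terminal vinyl of the ether arm, adds [2+2] across the propenyl double bond on C4a and cycloreverts to the C3=C4 alkene, the chain being carried by Ru=CHCH3 with loss of propene. The closest known reaction type is the ring-closing metathesis of aryl 1,1-dimethylallyl ethers with an ortho-alkenyl group to 2,2-dimethyl-2H-chromenes, including the isomerisation-then-metathesis tactic that uses propenyl partners. The one ring closed is the six-membered 2H-pyran (O1, C2, C3, C4, C4a, C8a), formed by direct ring-closing metathesis as an annulation onto the C4a–C8a bond of the carbocycle; the ring can hold only the Z alkene, so E- and Z-propenyl isomers of 10 converge on one product. No stereocentre is created: C4a, set in step 3, bears no hydrogen and is flanked by no allylic C–H, so it is carried through unchanged. The step needs chemoselectivity for the two less substituted alkenes over the two prenyl groups (which could close seven-membered rings) and over [3,3] rearrangement of the tertiary allyl enol ether; this should be secured by the syn 1,2-placement of the arms on the planar unit O1–C8a(=C8)–C4a, the gem-dimethyl (Thorpe–Ingold) effect at C2, the preference for six- over seven-membered closure and for di- over trisubstituted alkenes, and the 40 °C limit. Joining C3 and C4, two alkene carbons of the same polarity, as the last step on the free triketone removes the need for any protecting group.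

**Compound list**
1 | phlorisobutyrophenone, 2-methyl-1-(2,4,6-trihydroxyphenyl)propan-1-one | CC(C)C(=O)c1c(O)cc(O)cc1O | starting material
2 | prenyl bromide, 1-bromo-3-methylbut-2-ene | CC(C)=CCBr | starting material
3 | monoprenyl ketone, 2-methyl-1-[2,4,6-trihydroxy-3-(3-methylbut-2-en-1-yl)phenyl]propan-1-one | CC(C)C(=O)c1c(O)cc(O)c(CC=C(C)C)c1O | intermediate
4 | deoxycohumulone, 2-methyl-1-[2,4,6-trihydroxy-3,5-bis(3-methylbut-2-en-1-yl)phenyl]propan-1-one | CC(C)C(=O)c1c(O)c(CC=C(C)C)c(O)c(CC=C(C)C)c1O | intermediate
5 | 3-chloro-3-methylbut-1-yne | CC(C)(Cl)C#C | starting material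
6 | 1-{2,6-dihydroxy-3,5-bis(3-methylbut-2-en-1-yl)-4-[(2-methylbut-3-yn-2-yl)oxy]phenyl}-2-methylpropan-1-one (achiral) | CC(C)C(=O)c1c(O)c(CC=C(C)C)c(OC(C)(C)C#C)c(CC=C(C)C)c1O | intermediate
7 | allyl methyl carbonate | C=CCOC(=O)OC | starting material
8 | (6S)-3-hydroxy-2-isobutyryl-4,6-bis(3-methylbut-2-en-1-yl)-5-[(2-methylbut-3-yn-2-yl)oxy]-6-(prop-2-en-1-yl)cyclohexa-2,4-dien-1-one | CC(C)=CCC1=C(OC(C)(C)C#C)[C@](CC=C)(CC=C(C)C)C(=O)C(C(=O)C(C)C)=C1O | intermediate
9 | (6S)-3-hydroxy-2-isobutyryl-4,6-bis(3-methylbut-2-en-1-yl)-5-[(2-methylbut-3-en-2-yl)oxy]-6-(prop-2-en-1-yl)cyclohexa-2,4-dien-1-one | CC(C)=CCC1=C(OC(C)(C)C=C)[C@](CC=C)(CC=C(C)C)C(=O)C(C(=O)C(C)C)=C1O | intermediate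
10 | (6R)-3-hydroxy-2-isobutyryl-4,6-bis(3-methylbut-2-en-1-yl)-5-[(2-methylbut-3-en-2-yl)oxy]-6-[(1E)-prop-1-en-1-yl]cyclohexa-2,4-dien-1-one | CC(C)=CCC1=C(OC(C)(C)C=C)[C@](/C=C/C)(CC=C(C)C)C(=O)C(C(=O)C(C)C)=C1O | intermediate
11 | CNP0119032.1, (4aR)-7-hydroxy-2,2-dimethyl-4a,8-bis(3-methylbut-2-en-1-yl)-6-(2-methylpropanoyl)-2H-chromen-5(4aH)-one | CC(C)=CCC1=C2OC(C)(C)C=C[C@@]2(CC=C(C)C)C(=O)C(C(=O)C(C)C)=C1O | target

**Totals**
Total step count: 6. Longest linear sequence: 6 steps (1 to 11).

**Steps most likely to fail, with fallbacks**

Step 3. The process at risk is the discrimination between the two enantiotopic faces of each prenyl-bearing ring carbon (low enantioselectivity), with a second risk of ionisation of the propargylic ether by zerovalent palladium. The fallback sets out from 6 and replaces asymmetric catalysis by resolution. Classical base-mediated dearomatising C-allylation (allyl bromide, NaOMe, MeOH, 0 °C) should give 8 together with its mirror image, (6R)-3-hydroxy-2-isobutyryl-4,6-bis(3-methylbut-2-en-1-yl)-5-[(2-methylbut-3-yn-2-yl)oxy]-6-(prop-2-en-1-yl)cyclohexa-2,4-dien-1-one F1. Preparative chromatography on a chiral stationary phase (supercritical CO2/MeOH) separates the two, and the route is rejoined at 8. F1 is expected to racemise on warming in toluene through the degenerate [3,3] shift of its allyl group to the other prenyl-bearing carbon, so it should be recyclable.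

Step 2. The process at risk is ether formation at a hydroxyl flanked by two prenyl groups: incomplete conversion, alkylation at a chelated oxygen, or C-alkylation. The fallback sets out from 4 and inverts the order of events. The palladium-catalysed asymmetric allylic dearomatisation is run first on the free triol (conditions of step 3, ligand enantiomer selected for F2, 0.95 equiv of 7 to limit a second allylation) to give (6S)-3,5-dihydroxy-2-isobutyryl-4,6-bis(3-methylbut-2-en-1-yl)-6-(prop-2-en-1-yl)cyclohexa-2,4-dien-1-one F2. Its single non-chelated hydroxyl is now a vinylogous acid that DBU ionises fully. Copper-catalysed etherification with 5 (conditions of step 2) then gives 8, where the route is rejoined.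

Step 6. The process at risk is catalyst turnover: arrest by chelation to the β-triketone enol, or sluggish reaction at two alkenes that each adjoin a fully substituted carbon, which would let seven-membered closure onto a prenyl group or thermal [3,3] shift of the ether compete. The fallback sets out from 10 and uses a masked substrate with an early-metal alkylidene. The enol is silylated (TBSOTf, 2,6-lutidine, CH2Cl2, −78 °C) to (6R)-3-[(tert-butyldimethylsilyl)oxy]-2-isobutyryl-4,6-bis(3-methylbut-2-en-1-yl)-5-[(2-methylbut-3-en-2-yl)oxy]-6-[(1E)-prop-1-en-1-yl]cyclohexa-2,4-dien-1-one F3. The ring is closed with Mo(=CHCMe2Ph)(=N-2,6-i-Pr2C6H3)[OCMe(CF3)2]2 (benzene, rt) to (4aR)-7-[(tert-butyldimethylsilyl)oxy]-2,2-dimethyl-4a,8-bis(3-methylbut-2-en-1-yl)-6-(2-methylpropanoyl)-2H-chromen-5(4aH)-one F4. Cleavage of the silyl ether (HF·pyridine, THF, 0 °C) returns the route at 11.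

**Further compounds**
F1 | step 3 | (6R)-3-hydroxy-2-isobutyryl-4,6-bis(3-methylbut-2-en-1-yl)-5-[(2-methylbut-3-yn-2-yl)oxy]-6-(prop-2-en-1-yl)cyclohexa-2,4-dien-1-one | CC(C)=CCC1=C(OC(C)(C)C#C)[C@@](CC=C)(CC=C(C)C)C(=O)C(C(=O)C(C)C)=C1O
F2 | step 2 | (6S)-3,5-dihydroxy-2-isobutyryl-4,6-bis(3-methylbut-2-en-1-yl)-6-(prop-2-en-1-yl)cyclohexa-2,4-dien-1-one | CC(C)=CCC1=C(O)[C@](CC=C)(CC=C(C)C)C(=O)C(C(=O)C(C)C)=C1O
F3 | step 6 | (6R)-3-[(tert-butyldimethylsilyl)oxy]-2-isobutyryl-4,6-bis(3-methylbut-2-en-1-yl)-5-[(2-methylbut-3-en-2-yl)oxy]-6-[(1E)-prop-1-en-1-yl]cyclohexa-2,4-dien-1-one | CC(C)=CCC1=C(OC(C)(C)C=C)[C@](/C=C/C)(CC=C(C)C)C(=O)C(C(=O)C(C)C)=C1O[Si](C)(C)C(C)(C)C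
F4 | step 6 | (4aR)-7-[(tert-butyldimethylsilyl)oxy]-2,2-dimethyl-4a,8-bis(3-methylbut-2-en-1-yl)-6-(2-methylpropanoyl)-2H-chromen-5(4aH)-one | CC(C)=CCC1=C2OC(C)(C)C=C[C@@]2(CC=C(C)C)C(=O)C(C(=O)C(C)C)=C1O[Si](C)(C)C(C)(C)C
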